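**Retrosynthetic overview**
- C40 skeleton: two Wittig disconnections (C11=C12 and C11′=C12′) give the C15 phosphonium salt of the trihydroxy end (ring A), the commercial C10 dialdehyde and the C15 phosphonium salt of the furanoid end (ring B).
- Both C15 salts come from one alkynyl cyclic carbonate: Red-Al gives the (E)-diene cis-diol; anti-SN2′ copper hydride reduction followed by allenol cyclisation gives the dihydrofuran.
- The carbonate comes from the acetylide of (E)-3-methylpent-2-en-4-yn-1-ol and a silyl-protected 2,4-dihydroxy-2,6,6-trimethylcyclohexanone.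
- That ketone comes from ketoisophorone by organocatalytic asymmetric epoxidation (first stereocentre), reductive epoxide opening and hydroxyl-directed anti reduction.
- Ring order: both cyclohexane rings are carried in from ketoisophorone; the temporary cyclic carbonate closes in step 5 and the dihydrofuran of ring B, the only new ring, in step 9.

Assumption: the quinine-derived amine in step 1 is taken to give the (1R,6S) epoxide by analogy with 3-substituted cyclohexenones; if a first screen shows the opposite sense, the quinidine-derived pseudoenantiomer is used.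

**Step 1**
Reactants: 1 ketoisophorone (2,6,6-trimethylcyclohex-2-ene-1,4-dione)
Product: 2 (1R,6S)-1,3,3-trimethyl-7-oxabicyclo[4.1.0]heptane-2,5-dione
Conditions: 9-amino-9-deoxy-epi-quinine (10 mol %), CF3CO2H (20 mol %), 50% aq H2O2 (1.5 equiv), dioxane, 35 °C
Reagents that add atoms: hydrogen peroxide, OO
Why: Proposed new method: primary-amine iminium-catalysed asymmetric Weitz–Scheffer epoxidation on a cyclic 2-ene-1,4-dione, a substrate class where it has not been shown; the amine condenses only with the unhindered C4 carbonyl (C1 is flanked by the gem-dimethyl carbon and the methyl-bearing alkene carbon), the protonated quinuclidine steers H2O2 onto one face of the methyl-bearing β-carbon, and the enamine closes onto the O–O bond, so the catalyst sets the tertiary C–O centre (later C5 and C5′); the acidic, base-free medium suppresses the racemic hydroperoxide-anion background; closest known reaction: amine-salt-catalysed asymmetric epoxidation of 3-substituted cyclohex-2-enones with aqueous H2O2.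

**Step 2**
Reactants: 2 (1R,6S)-1,3,3-trimethyl-7-oxabicyclo[4.1.0]heptane-2,5-dione
Product: 3 (2R)-2-hydroxy-2,6,6-trimethylcyclohexane-1,4-dione
Conditions: (PhSe)2, NaBH4, EtOH, 0 °C; then AcOH, 2, 0 °C → rt
Reagents that add atoms: none
Why: Organoselenium reductive opening of an α,β-epoxy ketone: PhSe− attacks the secondary epoxide carbon next to the unhindered carbonyl (SN2), a second selenolate removes selenium to give the enol, and the tertiary C–O bond is never broken, so the (R) centre is kept.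

**Step 3**
Reactants: 3 (2R)-2-hydroxy-2,6,6-trimethylcyclohexane-1,4-dione
Product: 4 (2R,4S)-2,4-dihydroxy-2,6,6-trimethylcyclohexan-1-one
Conditions: Me4NBH(OAc)3, MeCN/AcOH (1:1), −30 → 0 °C
Reagents that add atoms: none
Why: Evans–Saksena hydroxyl-directed reduction: the axial tertiary hydroxyl binds boron and delivers hydride to the β-carbonyl from its own face, giving the anti-1,3-diol (new carbinol S, trans to the tertiary OH); the α-hydroxy ketone flanked by two quaternary carbons is not reduced.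

**Step 4**
Reactants: 4 (2R,4S)-2,4-dihydroxy-2,6,6-trimethylcyclohexan-1-one
Product: 5 (2R,4S)-4-[(tert-butyldimethylsilyl)oxy]-2-hydroxy-2,6,6-trimethylcyclohexan-1-one
Conditions: TBSCl, imidazole, DMF, 0 °C → rt
Reagents that add atoms: tert-butyldimethylsilyl chloride (TBSCl), CC(C)(C)[Si](C)(C)Cl
Why: Selective silylation of the secondary alcohol; the tertiary alcohol is too hindered for TBSCl/imidazole.

**Step 5**
Reactants: 5 (2R,4S)-4-[(tert-butyldimethylsilyl)oxy]-2-hydroxy-2,6,6-trimethylcyclohexan-1-one; 6 (E)-3-methylpent-2-en-4-yn-1-ol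
Product: 10 (3aR,6S,7aR)-6-[(tert-butyldimethylsilyl)oxy]-3a-[(3E)-5-hydroxy-3-methylpent-3-en-1-yn-1-yl]-4,4,7a-trimethylhexahydro-2H-1,3-benzodioxol-2-one (cyclic carbonate of the cis-diol), via enynol TMS ether 7 (not isolated), via TMS-protected alkynyl diol 8 (not isolated), via TMS-protected cyclic carbonate 9 (not isolated)
Conditions: 6, n-BuLi (1 equiv), Me3SiCl, THF, −78 °C; n-BuLi (1 equiv); 5 + LiN(SiMe3)2, −78 → 0 °C; CDI, 0 °C → rt; aq citric acid work-up
Reagents that add atoms: 1,1′-carbonyldiimidazole (CDI), O=C(n1ccnc1)n1ccnc1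
Why: 1,2-Addition of a lithium acetylide to a non-enolisable ketone, then trapping of the vicinal dialkoxide as the cyclic carbonate: in the chair with the C2 oxygen and one C6 methyl axial the acetylide enters axially from the opposite face (polar Felkin–Anh, anti to the α-oxygen), so the new tertiary oxygen is cis to the existing one (new centre R) and only this cis-diol can close the five-membered carbonate; the transient TMS ether falls off at the acidic work-up.

**Step 6**
Reactants: 10 (alkynyl cyclic carbonate, as in step 5)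
Product: 11 (1R,2S,5S)-5-[(tert-butyldimethylsilyl)oxy]-2-[(1E,3E)-5-hydroxy-3-methylpenta-1,3-dien-1-yl]-1,3,3-trimethylcyclohexane-1,2-diol
Conditions: NaAlH2(OCH2CH2OMe)2 (Red-Al, 6 equiv), THF, 0 °C → rt; aq Rochelle salt
Reagents that add atoms: none
Why: Red-Al first reduces the carbonate to the diol alkoxide, then the propargylic alkoxyaluminate delivers hydride intramolecularly (trans-hydroalumination), so protonolysis gives only the (7E)-alkene; no stereocentre is touched and TBS ethers survive.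

**Step 7**
Reactants: 11 (ring A dienetriol, as in step 6)
Product: 13 [(2E,4E)-5-[(1S,2R,4S)-4-[(tert-butyldimethylsilyl)oxy]-1,2-dihydroxy-2,6,6-trimethylcyclohexyl]-3-methylpenta-2,4-dien-1-yl]triphenylphosphonium bromide, via allylic bromide 12 (not isolated)
Conditions: CBr4 (1.1 equiv), PPh3 (1.1 equiv), 2,6-lutidine, CH2Cl2, 0 °C; then PPh3 (1.5 equiv), rt
Reagents that add atoms: carbon tetrabromide, BrC(Br)(Br)Br; triphenylphosphine, c1ccc(cc1)P(c1ccccc1)c1ccccc1
Why: Appel bromination of the primary allylic alcohol (the tertiary alcohols do not react at 0 °C) followed by SN2 quaternisation of PPh3, under non-acidic conditions that spare the ionisable tertiary allylic alcohol.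

**Step 8**
Reactants: 10 (alkynyl cyclic carbonate, as in step 5)
Product: 14 (1R,5S)-5-[(tert-butyldimethylsilyl)oxy]-2-[(3E)-5-hydroxy-3-methylpenta-1,3-dien-1-ylidene]-1,3,3-trimethylcyclohexan-1-ol, (aS)-allene with the C8 vinyl group on the face of the tertiary hydroxyl
Conditions: (IPr)CuCl (5 mol %; IPr = 1,3-bis(2,6-diisopropylphenyl)imidazol-2-ylidene), NaOt-Bu (10 mol %), (EtO)2MeSiH (2.5 equiv), toluene, 0 °C → rt; then K2CO3, MeOH
Reagents that add atoms: none
Why: Copper hydride-catalysed anti-SN2′ reduction of a propargylic carbonate: hydride enters at the alkyne terminus (C8) anti to the leaving C6–O bond, CO2 is lost, and centre-to-axis transfer gives the single allene epimer.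

**Step 9**
Reactants: 14 (α-hydroxy vinylallene, as in step 8)
Product: 15 (2E)-3-[(2R,6S,7aR)-6-[(tert-butyldimethylsilyl)oxy]-4,4,7a-trimethyl-2,4,5,6,7,7a-hexahydro-1-benzofuran-2-yl]but-2-en-1-ol
Conditions: AgNO3 (20 mol %), CaCO3, acetone/H2O (4:1), rt, dark
Reagents that add atoms: none
Why: Silver-catalysed 5-endo cycloisomerisation of an α-hydroxyallene to a 2,5-dihydrofuran with axis-to-centre chirality transfer: the hydroxyl adds to the terminal allene carbon in the ring plane while H and the vinyl group keep their sides, giving the 8R centre (side chain trans to the angular methyl).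

**Step 10**
Reactants: 15 (ring B allylic alcohol, as in step 9)
Product: 17 [(2E)-3-[(2R,6S,7aR)-6-[(tert-butyldimethylsilyl)oxy]-4,4,7a-trimethyl-2,4,5,6,7,7a-hexahydro-1-benzofuran-2-yl]but-2-en-1-yl]triphenylphosphonium bromide, via allylic bromide 16 (not isolated)
Conditions: CBr4 (1.1 equiv), PPh3 (1.1 equiv), 2,6-lutidine, CH2Cl2, 0 °C; then PPh3 (1.5 equiv), rt
Reagents that add atoms: carbon tetrabromide, BrC(Br)(Br)Br; triphenylphosphine, c1ccc(cc1)P(c1ccccc1)c1ccccc1
Why: Appel bromination and phosphine quaternisation under neutral conditions, which avoids acid-induced ionisation and epimerisation of the doubly allylic C8–O bond.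

**Step 11**
Reactants: 13 (ring A phosphonium bromide, as in step 7); 18 (2E,4E,6E)-2,7-dimethylocta-2,4,6-trienedial (3 equiv)
Product: 19 (2E,4E,6E,8E,10E,12E)-13-[(1S,2R,4S)-4-[(tert-butyldimethylsilyl)oxy]-1,2-dihydroxy-2,6,6-trimethylcyclohexyl]-2,7,11-trimethyltrideca-2,4,6,8,10,12-hexaenal
Conditions: NaOMe, MeOH/CH2Cl2, 0 °C → rt; then heptane/EtOAc, 80 °C (Z → E)
Reagents that add atoms: none
Why: Wittig olefination of the semi-stabilised C15 ylide; the excess of symmetrical dialdehyde gives mono-condensation, and the new C11=C12 bond is equilibrated thermally to E.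

**Step 12**
Reactants: 19 (C25 aldehyde, as in step 11); 17 (ring B phosphonium bromide, as in step 10)
Product: 20 (all-E)-(3S,5R,6S,3′S,5′R,8′R)-3,3′-bis-O-(tert-butyldimethylsilyl)-5′,8′-epoxy-5,6,5′,8′-tetrahydro-β,β-carotene-3,5,6,3′-tetrol
Conditions: NaOMe, MeOH/CH2Cl2, 0 °C → rt; then heptane/EtOAc, 80 °C (Z → E)
Reagents that add atoms: none
Why: Second Wittig olefination closes the C40 polyene at C11′=C12′; the base-only medium leaves the furanoid C8′ centre and the tertiary diol untouched.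

**Step 13**
Reactants: 20 (bis-TBS ether, as in step 12)
Product: 21 (all-E)-(3S,5R,6S,3′S,5′R,8′R)-5′,8′-epoxy-5,6,5′,8′-tetrahydro-β,β-carotene-3,5,6,3′-tetrol (target)
Conditions: Bu4NF, THF, 0 °C → rt, dark, argon
Reagents that add atoms: none
Why: Fluoride cleavage of the two secondary TBS ethers under non-acidic conditions, so C8′ is not epimerised and the tertiary allylic alcohol is not ionised.

**Compound list**
1 | ketoisophorone (2,6,6-trimethylcyclohex-2-ene-1,4-dione) | CC1=CC(=O)CC(C)(C)C1=O | starting material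
2 | (1R,6S)-1,3,3-trimethyl-7-oxabicyclo[4.1.0]heptane-2,5-dione | C[C@@]12O[C@@H]1C(=O)CC(C)(C)C2=O | intermediate
3 | (2R)-2-hydroxy-2,6,6-trimethylcyclohexane-1,4-dione | C[C@@]1(O)CC(=O)CC(C)(C)C1=O | intermediate
4 | (2R,4S)-2,4-dihydroxy-2,6,6-trimethylcyclohexan-1-one | C[C@@]1(O)C[C@@H](O)CC(C)(C)C1=O | intermediate
5 | (2R,4S)-4-[(tert-butyldimethylsilyl)oxy]-2-hydroxy-2,6,6-trimethylcyclohexan-1-one | C[C@@]1(O)C[C@@H](O[Si](C)(C)C(C)(C)C)CC(C)(C)C1=O | intermediate
6 | (E)-3-methylpent-2-en-4-yn-1-ol | C#C/C(C)=C/CO | starting material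
7 | (E)-trimethyl[(3-methylpent-2-en-4-yn-1-yl)oxy]silane | C#C/C(C)=C/CO[Si](C)(C)C | intermediate
8 | (1R,2R,5S)-5-[(tert-butyldimethylsilyl)oxy]-1,3,3-trimethyl-2-[(3E)-3-methyl-5-[(trimethylsilyl)oxy]pent-3-en-1-yn-1-yl]cyclohexane-1,2-diol (formed as its dilithium alkoxide) | C[Si](C)(C)OC/C=C(C)/C#C[C@]1(O)C(C)(C)C[C@H](O[Si](C)(C)C(C)(C)C)C[C@@]1(C)O | intermediate
9 | (3aR,6S,7aR)-6-[(tert-butyldimethylsilyl)oxy]-4,4,7a-trimethyl-3a-[(3E)-3-methyl-5-[(trimethylsilyl)oxy]pent-3-en-1-yn-1-yl]hexahydro-2H-1,3-benzodioxol-2-one | C[Si](C)(C)OC/C=C(C)/C#C[C@@]12OC(=O)O[C@]1(C)C[C@@H](O[Si](C)(C)C(C)(C)C)CC2(C)C | intermediate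
10 | (3aR,6S,7aR)-6-[(tert-butyldimethylsilyl)oxy]-3a-[(3E)-5-hydroxy-3-methylpent-3-en-1-yn-1-yl]-4,4,7a-trimethylhexahydro-2H-1,3-benzodioxol-2-one | OC/C=C(C)/C#C[C@@]12OC(=O)O[C@]1(C)C[C@@H](O[Si](C)(C)C(C)(C)C)CC2(C)C | intermediate
11 | (1R,2S,5S)-5-[(tert-butyldimethylsilyl)oxy]-2-[(1E,3E)-5-hydroxy-3-methylpenta-1,3-dien-1-yl]-1,3,3-trimethylcyclohexane-1,2-diol | OC/C=C(C)/C=C/[C@]1(O)C(C)(C)C[C@H](O[Si](C)(C)C(C)(C)C)C[C@@]1(C)O | intermediate
12 | (1R,2S,5S)-2-[(1E,3E)-5-bromo-3-methylpenta-1,3-dien-1-yl]-5-[(tert-butyldimethylsilyl)oxy]-1,3,3-trimethylcyclohexane-1,2-diol | BrC/C=C(C)/C=C/[C@]1(O)C(C)(C)C[C@H](O[Si](C)(C)C(C)(C)C)C[C@@]1(C)O | intermediate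
13 | [(2E,4E)-5-[(1S,2R,4S)-4-[(tert-butyldimethylsilyl)oxy]-1,2-dihydroxy-2,6,6-trimethylcyclohexyl]-3-methylpenta-2,4-dien-1-yl]triphenylphosphonium bromide | c1ccc(cc1)[P+](c1ccccc1)(c1ccccc1)C/C=C(C)/C=C/[C@]1(O)C(C)(C)C[C@H](O[Si](C)(C)C(C)(C)C)C[C@@]1(C)O.[Br-] | intermediate
14 | (1R,5S)-5-[(tert-butyldimethylsilyl)oxy]-2-[(3E)-5-hydroxy-3-methylpenta-1,3-dien-1-ylidene]-1,3,3-trimethylcyclohexan-1-ol, (aS)-allene, C8 vinyl group on the face of the tertiary hydroxyl | OC/C=C(C)/C([H])=[C@]=C1C(C)(C)C[C@H](O[Si](C)(C)C(C)(C)C)C[C@@]1(C)O | intermediate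
15 | (2E)-3-[(2R,6S,7aR)-6-[(tert-butyldimethylsilyl)oxy]-4,4,7a-trimethyl-2,4,5,6,7,7a-hexahydro-1-benzofuran-2-yl]but-2-en-1-ol | OC/C=C(C)/[C@H]1C=C2C(C)(C)C[C@H](O[Si](C)(C)C(C)(C)C)C[C@@]2(C)O1 | intermediate
16 | (2R,6S,7aR)-2-[(2E)-4-bromobut-2-en-2-yl]-6-[(tert-butyldimethylsilyl)oxy]-4,4,7a-trimethyl-2,4,5,6,7,7a-hexahydro-1-benzofuran | BrC/C=C(C)/[C@H]1C=C2C(C)(C)C[C@H](O[Si](C)(C)C(C)(C)C)C[C@@]2(C)O1 | intermediate
17 | [(2E)-3-[(2R,6S,7aR)-6-[(tert-butyldimethylsilyl)oxy]-4,4,7a-trimethyl-2,4,5,6,7,7a-hexahydro-1-benzofuran-2-yl]but-2-en-1-yl]triphenylphosphonium bromide | c1ccc(cc1)[P+](c1ccccc1)(c1ccccc1)C/C=C(C)/[C@H]1C=C2C(C)(C)C[C@H](O[Si](C)(C)C(C)(C)C)C[C@@]2(C)O1.[Br-] | intermediate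
18 | (2E,4E,6E)-2,7-dimethylocta-2,4,6-trienedial | O=C/C(C)=C/C=C/C=C(C)/C=O | starting material
19 | (2E,4E,6E,8E,10E,12E)-13-[(1S,2R,4S)-4-[(tert-butyldimethylsilyl)oxy]-1,2-dihydroxy-2,6,6-trimethylcyclohexyl]-2,7,11-trimethyltrideca-2,4,6,8,10,12-hexaenal | O=C/C(C)=C/C=C/C=C(C)/C=C/C=C(C)/C=C/[C@]1(O)C(C)(C)C[C@H](O[Si](C)(C)C(C)(C)C)C[C@@]1(C)O | intermediate
20 | (all-E)-(3S,5R,6S,3′S,5′R,8′R)-3,3′-bis-O-(tert-butyldimethylsilyl)-5′,8′-epoxy-5,6,5′,8′-tetrahydro-β,β-carotene-3,5,6,3′-tetrol | CC(/C=C/C=C(C)/C=C/[C@]1(O)C(C)(C)C[C@H](O[Si](C)(C)C(C)(C)C)C[C@@]1(C)O)=C\C=C\C=C(C)\C=C\C=C(/C)[C@H]1C=C2C(C)(C)C[C@H](O[Si](C)(C)C(C)(C)C)C[C@@]2(C)O1 | intermediate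
21 | (all-E)-(3S,5R,6S,3′S,5′R,8′R)-5′,8′-epoxy-5,6,5′,8′-tetrahydro-β,β-carotene-3,5,6,3′-tetrol | CC(/C=C/C=C(C)/C=C/[C@]1(O)C(C)(C)C[C@H](O)C[C@@]1(C)O)=C\C=C\C=C(C)\C=C\C=C(/C)[C@H]1C=C2C(C)(C)C[C@H](O)C[C@@]2(C)O1 | target

**Step count and risks**
Total steps: 13. Longest linear sequence: 10 steps (1, 2, 3, 4, 5, 8, 9, 10, 12, 13; the branch 1–5, 6, 7, 11, 12, 13 is equally long).

The three steps most likely to fail:

- **Step 1 (proposed new step).** The ene-dione may undergo aza-Michael addition to the amine catalyst or racemic background epoxidation, so conversion or ee may be low. The fallback uses known chemistry, sets out from 1 and comes back at 5, bypassing 2–4. Ketoisophorone is reduced at the unhindered carbonyl by Ru-catalysed asymmetric transfer hydrogenation (RuCl(p-cymene)(TsDPEN), i-PrOH, using the TsDPEN antipode that gives the 4S alcohol) to (4S)-4-hydroxy-2,6,6-trimethylcyclohex-2-en-1-one F1. Silylation (TBSCl, imidazole) gives (4S)-4-[(tert-butyldimethylsilyl)oxy]-2,6,6-trimethylcyclohex-2-en-1-one F2. Mukaiyama-type reductive α-hydroxylation of the enone (Mn(dpm)3 cat., PhSiH3, O2, i-PrOH; then P(OEt)3) places the tertiary hydroxyl at the methyl-bearing carbon, with O2 expected to be captured anti to the silyloxy group, to give 5. The cis isomer is removed by chromatography.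

- **Step 5.** The hindered α-alkoxido ketone may add the functionalised acetylide sluggishly or with poor facial selectivity, and the one-pot carbonate closure hides the diastereomer ratio. The fallback sets out from 5 and comes back at 10. The small nucleophile HC≡CMgBr (excess, CeCl3, THF) gives (1R,2R,5S)-5-[(tert-butyldimethylsilyl)oxy]-2-ethynyl-1,3,3-trimethylcyclohexane-1,2-diol F3, which is isolated so that the cis-diol can be purified. The C8–C9 bond is then made by Sonogashira coupling (PdCl2(PPh3)2, CuI, Et3N) with (E)-3-iodobut-2-en-1-ol F4, giving (1R,2R,5S)-5-[(tert-butyldimethylsilyl)oxy]-2-[(3E)-5-hydroxy-3-methylpent-3-en-1-yn-1-yl]-1,3,3-trimethylcyclohexane-1,2-diol F5. Selective silylation of the primary alcohol (Me3SiCl, imidazole, −20 °C; this is 8), CDI/DBU (this is 9) and acidic work-up give 10.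

- **Step 8.** The cyclic carbonate may react sluggishly or with incomplete anti selectivity, which would lower the C8′ purity after step 9. The fallback sets out from 11, replaces steps 8 and 9, and comes back at 15. The primary alcohol of 11 is acetylated (Ac2O, pyridine, 0 °C) to (2E,4E)-5-[(1S,2R,4S)-4-[(tert-butyldimethylsilyl)oxy]-1,2-dihydroxy-2,6,6-trimethylcyclohexyl]-3-methylpenta-2,4-dien-1-yl acetate F6. The classical acid-induced furanoid cyclodehydration of the 5,6-diol (camphorsulfonic acid cat., CH2Cl2, 0 °C) gives (2E)-3-[(2R,6S,7aR)-6-[(tert-butyldimethylsilyl)oxy]-4,4,7a-trimethyl-2,4,5,6,7,7a-hexahydro-1-benzofuran-2-yl]but-2-en-1-yl acetate F7 together with its C2 epimer, (2E)-3-[(2S,6S,7aR)-6-[(tert-butyldimethylsilyl)oxy]-4,4,7a-trimethyl-2,4,5,6,7,7a-hexahydro-1-benzofuran-2-yl]but-2-en-1-yl acetate F8. The epimers are separated by HPLC, and methanolysis of F7 (K2CO3, MeOH) gives 15.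

**Further compounds**
F1 | step 1 | (4S)-4-hydroxy-2,6,6-trimethylcyclohex-2-en-1-one | CC1=C[C@@H](O)CC(C)(C)C1=O
F2 | step 1 | (4S)-4-[(tert-butyldimethylsilyl)oxy]-2,6,6-trimethylcyclohex-2-en-1-one | CC1=C[C@@H](O[Si](C)(C)C(C)(C)C)CC(C)(C)C1=O
F3 | step 5 | (1R,2R,5S)-5-[(tert-butyldimethylsilyl)oxy]-2-ethynyl-1,3,3-trimethylcyclohexane-1,2-diol | C#C[C@]1(O)C(C)(C)C[C@H](O[Si](C)(C)C(C)(C)C)C[C@@]1(C)O
F4 | step 5 | (E)-3-iodobut-2-en-1-ol | C/C(I)=C\CO
F5 | step 5 | (1R,2R,5S)-5-[(tert-butyldimethylsilyl)oxy]-2-[(3E)-5-hydroxy-3-methylpent-3-en-1-yn-1-yl]-1,3,3-trimethylcyclohexane-1,2-diol | OC/C=C(C)/C#C[C@]1(O)C(C)(C)C[C@H](O[Si](C)(C)C(C)(C)C)C[C@@]1(C)O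
F6 | step 8 | (2E,4E)-5-[(1S,2R,4S)-4-[(tert-butyldimethylsilyl)oxy]-1,2-dihydroxy-2,6,6-trimethylcyclohexyl]-3-methylpenta-2,4-dien-1-yl acetate | CC(=O)OC/C=C(C)/C=C/[C@]1(O)C(C)(C)C[C@H](O[Si](C)(C)C(C)(C)C)C[C@@]1(C)O
F7 | step 8 | (2E)-3-[(2R,6S,7aR)-6-[(tert-butyldimethylsilyl)oxy]-4,4,7a-trimethyl-2,4,5,6,7,7a-hexahydro-1-benzofuran-2-yl]but-2-en-1-yl acetate | CC(=O)OC/C=C(C)/[C@H]1C=C2C(C)(C)C[C@H](O[Si](C)(C)C(C)(C)C)C[C@@]2(C)O1
F8 | step 8 | (2E)-3-[(2S,6S,7aR)-6-[(tert-butyldimethylsilyl)oxy]-4,4,7a-trimethyl-2,4,5,6,7,7a-hexahydro-1-benzofuran-2-yl]but-2-en-1-yl acetate | CC(=O)OC/C=C(C)/[C@@H]1C=C2C(C)(C)C[C@H](O[Si](C)(C)C(C)(C)C)C[C@@]2(C)O1
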